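**Retrosynthetic overview**
1. Sarmentosumin C (21) ⇐ global hydrogenolysis of heptabenzyl ether 20. The C2–Ph bond and the only stereocentre ⇐ late-stage Pd(II)/(R)-t-BuPyOx enantioselective conjugate addition of PhB(OH)2 to the fully assembled chromone 18 (key step; no o-quinone-methide benzylation of pinocembrin, no chalcone cyclisation).
2. 18 ⇐ Negishi sp2–sp3 union of 6-iodochromone 8 with the tetrameric benzylzinc 17.
3. Chain chloride 16 ⇐ three rounds of Suzuki coupling (benzyl bromide + boronic acid 10) and halogenation, starting from bromide 3.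
4. 8 ⇐ acetophenone 1 by ortho-iodination/Negishi (C8 arm), a second iodination (C6 handle) and DMF-DMA annulation.
5. Ring order: the A ring and all phenol rings are bought; the pyranone C ring is closed in step 4; the phenyl B ring is attached last (step 13), which makes C2 stereogenic.

Assumption 1: compounds 1, 3, 9 and 19 are bought as catalogue chemicals.
Assumption 2: the (R)-ligand is taken to give 2S because the (S)-ligand is known to give (R)-β-aryl ketones by the same enone-face model; the sense is confirmed by CD of 20, and the ligand enantiomer is switched if it proves opposite.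

**Route**

Step 1
Reactants: 1 1-[2,4-bis(benzyloxy)-6-hydroxyphenyl]ethan-1-one
Product: 2 1-[4,6-bis(benzyloxy)-2-hydroxy-3-iodophenyl]ethan-1-one
Conditions: NIS (1.0 eq), TFA (10 mol %), MeCN, –10 °C → rt
Reagents that add atoms: N-iodosuccinimide, O=C1CCC(=O)N1I
Why: Electrophilic aromatic iodination of an acylphloroglucinol, where C3 (ortho to the free chelated OH, flanked by one OBn) reacts ahead of C5 (buried between two OBn groups); regiochemistry is checked by NOE of the remaining ArH to both OCH2Ph groups.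

Step 2
Reactants: 2 1-[4,6-bis(benzyloxy)-2-hydroxy-3-iodophenyl]ethan-1-one; 3 1-(benzyloxy)-2-(bromomethyl)benzene
Product: 5 1-{4,6-bis(benzyloxy)-3-[2-(benzyloxy)benzyl]-2-hydroxyphenyl}ethan-1-one, via [2-(benzyloxy)benzyl]zinc bromide 4 (not isolated)
Conditions: (i) 3 (2.4 eq), Zn dust, LiCl, THF, 0 °C → rt; (ii) slow addition to 2, Pd(OAc)2 (2 mol %), SPhos (4 mol %), THF, rt → 45 °C; aq NH4Cl
Reagents that add atoms: none
Why: Negishi sp2–sp3 coupling, in which LiCl-promoted zinc insertion gives the benzylzinc and Pd/SPhos couples it with the ortho-substituted aryl iodide despite the free phenol (which consumes one extra equivalent of 4), the ketone being inert to RZnX.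

Step 3
Reactants: 5 1-{4,6-bis(benzyloxy)-3-[2-(benzyloxy)benzyl]-2-hydroxyphenyl}ethan-1-one
Product: 6 1-{4,6-bis(benzyloxy)-3-[2-(benzyloxy)benzyl]-2-hydroxy-5-iodophenyl}ethan-1-one
Conditions: NIS (1.1 eq), TFA (10 mol %), MeCN/CH2Cl2, 0 °C → rt
Reagents that add atoms: N-iodosuccinimide, O=C1CCC(=O)N1I
Why: Electrophilic aromatic iodination at the only open position of the A ring, which is activated by three oxygens (ortho, ortho, para) and is far more nucleophilic than the mono-alkoxy pendant ring.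

Step 4
Reactants: 6 1-{4,6-bis(benzyloxy)-3-[2-(benzyloxy)benzyl]-2-hydroxy-5-iodophenyl}ethan-1-one
Product: 8 5,7-bis(benzyloxy)-8-[2-(benzyloxy)benzyl]-6-iodo-4H-chromen-4-one, via dimethylaminoenone 7 (not isolated)
Conditions: DMF-DMA (3 eq), toluene, 95 °C; evaporate; conc. HCl, CH2Cl2, rt
Reagents that add atoms: N,N-dimethylformamide dimethyl acetal, COC(OC)N(C)C
Why: Enaminone route to chromones, in which the acetyl CH3 condenses with DMF-DMA and the only free phenol adds to the enaminone with loss of Me2NH, so the benzyl arm ends at C8 and the iodine at C6 without ambiguity.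

Step 5
Reactants: 9 [4-(benzyloxy)-3-formylphenyl]boronic acid
Product: 10 [4-(benzyloxy)-3-(hydroxymethyl)phenyl]boronic acid
Conditions: NaBH4, MeOH/THF, 0 °C; aq NH4Cl to pH 6
Reagents that add atoms: none
Why: Chemoselective borohydride reduction of the aldehyde, with the boronic acid untouched (the meta relationship rules out benzoxaborole formation).

Step 6
Reactants: 3 1-(benzyloxy)-2-(bromomethyl)benzene; 10 [4-(benzyloxy)-3-(hydroxymethyl)phenyl]boronic acid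
Product: 11 {2-(benzyloxy)-5-[2-(benzyloxy)benzyl]phenyl}methanol
Conditions: Pd(PPh3)4 (3 mol %), K2CO3 (2 M aq), DME, 80 °C
Reagents that add atoms: none
Why: Suzuki–Miyaura sp3–sp2 coupling of a benzylic bromide, where the boron position fixes the new CH2 para to the OBn of the incoming ring and the free CH2OH is tolerated.

Step 7
Reactants: 11 {2-(benzyloxy)-5-[2-(benzyloxy)benzyl]phenyl}methanol
Product: 12 1-(benzyloxy)-2-(bromomethyl)-4-[2-(benzyloxy)benzyl]benzene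
Conditions: PBr3 (0.4 eq), CH2Cl2, 0 °C
Reagents that add atoms: phosphorus tribromide, BrP(Br)Br
Why: Bromination of a primary benzylic alcohol (SN2 on the phosphite ester); aryl benzyl ethers survive at 0 °C.

Step 8
Reactants: 12 1-(benzyloxy)-2-(bromomethyl)-4-[2-(benzyloxy)benzyl]benzene; 10 [4-(benzyloxy)-3-(hydroxymethyl)phenyl]boronic acid
Product: 13 {2-(benzyloxy)-5-[2-(benzyloxy)-5-[2-(benzyloxy)benzyl]benzyl]phenyl}methanol
Conditions: Pd(PPh3)4 (3 mol %), K2CO3 (2 M aq), DME, 80 °C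
Reagents that add atoms: none
Why: Second Suzuki–Miyaura sp3–sp2 coupling, with the same regiocontrol by the boron position as in step 6.

Step 9
Reactants: 13 {2-(benzyloxy)-5-[2-(benzyloxy)-5-[2-(benzyloxy)benzyl]benzyl]phenyl}methanol
Product: 14 1-(benzyloxy)-2-(bromomethyl)-4-{2-(benzyloxy)-5-[2-(benzyloxy)benzyl]benzyl}benzene
Conditions: PBr3 (0.4 eq), CH2Cl2, 0 °C
Reagents that add atoms: phosphorus tribromide, BrP(Br)Br
Why: Benzylic alcohol to bromide as in step 7.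

Step 10
Reactants: 14 1-(benzyloxy)-2-(bromomethyl)-4-{2-(benzyloxy)-5-[2-(benzyloxy)benzyl]benzyl}benzene; 10 [4-(benzyloxy)-3-(hydroxymethyl)phenyl]boronic acid
Product: 15 {2-(benzyloxy)-5-[2-(benzyloxy)-5-[2-(benzyloxy)-5-[2-(benzyloxy)benzyl]benzyl]benzyl]phenyl}methanol
Conditions: Pd(PPh3)4 (3 mol %), K2CO3 (2 M aq), DME, 80 °C
Reagents that add atoms: none
Why: Third Suzuki–Miyaura sp3–sp2 coupling, completing the ortho/para-linked four-ring chain.

Step 11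
Reactants: 15 {2-(benzyloxy)-5-[2-(benzyloxy)-5-[2-(benzyloxy)-5-[2-(benzyloxy)benzyl]benzyl]benzyl]phenyl}methanol
Product: 16 1-(benzyloxy)-2-(chloromethyl)-4-{2-(benzyloxy)-5-[2-(benzyloxy)-5-[2-(benzyloxy)benzyl]benzyl]benzyl}benzene
Conditions: SOCl2 (1.2 eq), DMF (cat.), CH2Cl2, 0 °C → rt
Reagents that add atoms: thionyl chloride, O=S(Cl)Cl
Why: Chlorination of the benzylic alcohol via the chlorosulfite; the chloride is chosen because benzylic chlorides give the least Wurtz coupling on zinc insertion.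

Step 12
Reactants: 16 1-(benzyloxy)-2-(chloromethyl)-4-{2-(benzyloxy)-5-[2-(benzyloxy)-5-[2-(benzyloxy)benzyl]benzyl]benzyl}benzene; 8 5,7-bis(benzyloxy)-8-[2-(benzyloxy)benzyl]-6-iodo-4H-chromen-4-one
Product: 18 5,7-bis(benzyloxy)-8-[2-(benzyloxy)benzyl]-6-{2-(benzyloxy)-5-[2-(benzyloxy)-5-[2-(benzyloxy)-5-[2-(benzyloxy)benzyl]benzyl]benzyl]benzyl}-4H-chromen-4-one, via tetra-aryl benzylzinc chloride 17 (not isolated)
Conditions: (i) 16 (1.3 eq), Zn dust, LiCl, THF, 25 °C; (ii) 8, Pd(OAc)2 (5 mol %), SPhos (10 mol %), THF, 25 → 50 °C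
Reagents that add atoms: none
Why: Negishi sp2–sp3 fragment union, in which Pd/SPhos inserts into the di-ortho-alkoxy aryl iodide and the primary benzylzinc transmetalates readily, while the chromone has no acidic proton and does not take up RZnCl uncatalysed.

Step 13
Reactants: 18 5,7-bis(benzyloxy)-8-[2-(benzyloxy)benzyl]-6-{2-(benzyloxy)-5-[2-(benzyloxy)-5-[2-(benzyloxy)-5-[2-(benzyloxy)benzyl]benzyl]benzyl]benzyl}-4H-chromen-4-one; 19 phenylboronic acid
Product: 20 (2S)-5,7-bis(benzyloxy)-8-[2-(benzyloxy)benzyl]-6-{2-(benzyloxy)-5-[2-(benzyloxy)-5-[2-(benzyloxy)-5-[2-(benzyloxy)benzyl]benzyl]benzyl]benzyl}-2-phenylchroman-4-one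
Conditions: Pd(OCOCF3)2 (10 mol %), (R)-t-BuPyOx (12 mol %), NH4PF6 (30 mol %), 19 (3 eq), H2O (5 eq), ClCH2CH2Cl, 60 °C
Reagents that add atoms: none
Why: Pd(II)-catalysed asymmetric conjugate addition of an arylboronic acid to a chromone, in which the aryl–Pd adds across C2=C3 and water protonates the Pd enolate; the tert-butyl oxazoline of the ligand selects the enone face and so sets C2 as S, at a site remote from the crowded A ring.

Step 14
Reactants: 20 (2S)-5,7-bis(benzyloxy)-8-[2-(benzyloxy)benzyl]-6-{2-(benzyloxy)-5-[2-(benzyloxy)-5-[2-(benzyloxy)-5-[2-(benzyloxy)benzyl]benzyl]benzyl]benzyl}-2-phenylchroman-4-one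
Product: 21 sarmentosumin C, (2S)-5,7-dihydroxy-8-(2-hydroxybenzyl)-6-{2-hydroxy-5-[2-hydroxy-5-[2-hydroxy-5-(2-hydroxybenzyl)benzyl]benzyl]benzyl}-2-phenylchroman-4-one
Conditions: H2 (1 atm), 10 % Pd/C, THF/MeOH, rt, stopped at 7 eq H2 uptake
Reagents that add atoms: none
Why: Hydrogenolysis of seven aryl benzyl ethers under neutral conditions, which cannot trigger retro-oxa-Michael opening so C2 stays S; the diarylmethane CH2 groups and the ketone are inert at 1 atm.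

**Compound list**
1 | 1-[2,4-bis(benzyloxy)-6-hydroxyphenyl]ethan-1-one | CC(=O)c1c(O)cc(OCc2ccccc2)cc1OCc1ccccc1 | starting material
2 | 1-[4,6-bis(benzyloxy)-2-hydroxy-3-iodophenyl]ethan-1-one | CC(=O)c1c(O)c(I)c(OCc2ccccc2)cc1OCc1ccccc1 | intermediate
3 | 1-(benzyloxy)-2-(bromomethyl)benzene | BrCc1ccccc1OCc1ccccc1 | starting material
4 | [2-(benzyloxy)benzyl]zinc bromide | Br[Zn]Cc1ccccc1OCc1ccccc1 | intermediate
5 | 1-{4,6-bis(benzyloxy)-3-[2-(benzyloxy)benzyl]-2-hydroxyphenyl}ethan-1-one | CC(=O)c1c(O)c(Cc2ccccc2OCc2ccccc2)c(OCc2ccccc2)cc1OCc1ccccc1 | intermediate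
6 | 1-{4,6-bis(benzyloxy)-3-[2-(benzyloxy)benzyl]-2-hydroxy-5-iodophenyl}ethan-1-one | CC(=O)c1c(O)c(Cc2ccccc2OCc2ccccc2)c(OCc2ccccc2)c(I)c1OCc1ccccc1 | intermediate
7 | (E)-1-{4,6-bis(benzyloxy)-3-[2-(benzyloxy)benzyl]-2-hydroxy-5-iodophenyl}-3-(dimethylamino)prop-2-en-1-one | CN(C)/C=C/C(=O)c1c(O)c(Cc2ccccc2OCc2ccccc2)c(OCc2ccccc2)c(I)c1OCc1ccccc1 | intermediate
8 | 5,7-bis(benzyloxy)-8-[2-(benzyloxy)benzyl]-6-iodo-4H-chromen-4-one | O=c1ccoc2c(Cc3ccccc3OCc3ccccc3)c(OCc3ccccc3)c(I)c(OCc3ccccc3)c12 | intermediate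
9 | [4-(benzyloxy)-3-formylphenyl]boronic acid | O=Cc1cc(B(O)O)ccc1OCc1ccccc1 | starting material
10 | [4-(benzyloxy)-3-(hydroxymethyl)phenyl]boronic acid | OCc1cc(B(O)O)ccc1OCc1ccccc1 | intermediate
11 | {2-(benzyloxy)-5-[2-(benzyloxy)benzyl]phenyl}methanol | OCc1cc(Cc2ccccc2OCc2ccccc2)ccc1OCc1ccccc1 | intermediate
12 | 1-(benzyloxy)-2-(bromomethyl)-4-[2-(benzyloxy)benzyl]benzene | BrCc1cc(Cc2ccccc2OCc2ccccc2)ccc1OCc1ccccc1 | intermediate
13 | {2-(benzyloxy)-5-[2-(benzyloxy)-5-[2-(benzyloxy)benzyl]benzyl]phenyl}methanol | OCc1cc(Cc2cc(Cc3ccccc3OCc3ccccc3)ccc2OCc2ccccc2)ccc1OCc1ccccc1 | intermediate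
14 | 1-(benzyloxy)-2-(bromomethyl)-4-{2-(benzyloxy)-5-[2-(benzyloxy)benzyl]benzyl}benzene | BrCc1cc(Cc2cc(Cc3ccccc3OCc3ccccc3)ccc2OCc2ccccc2)ccc1OCc1ccccc1 | intermediate
15 | {2-(benzyloxy)-5-[2-(benzyloxy)-5-[2-(benzyloxy)-5-[2-(benzyloxy)benzyl]benzyl]benzyl]phenyl}methanol | OCc1cc(Cc2cc(Cc3cc(Cc4ccccc4OCc4ccccc4)ccc3OCc3ccccc3)ccc2OCc2ccccc2)ccc1OCc1ccccc1 | intermediate
16 | 1-(benzyloxy)-2-(chloromethyl)-4-{2-(benzyloxy)-5-[2-(benzyloxy)-5-[2-(benzyloxy)benzyl]benzyl]benzyl}benzene | ClCc1cc(Cc2cc(Cc3cc(Cc4ccccc4OCc4ccccc4)ccc3OCc3ccccc3)ccc2OCc2ccccc2)ccc1OCc1ccccc1 | intermediate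
17 | {2-(benzyloxy)-5-[2-(benzyloxy)-5-[2-(benzyloxy)-5-[2-(benzyloxy)benzyl]benzyl]benzyl]benzyl}zinc chloride | Cl[Zn]Cc1cc(Cc2cc(Cc3cc(Cc4ccccc4OCc4ccccc4)ccc3OCc3ccccc3)ccc2OCc2ccccc2)ccc1OCc1ccccc1 | intermediate
18 | 5,7-bis(benzyloxy)-8-[2-(benzyloxy)benzyl]-6-{2-(benzyloxy)-5-[2-(benzyloxy)-5-[2-(benzyloxy)-5-[2-(benzyloxy)benzyl]benzyl]benzyl]benzyl}-4H-chromen-4-one | O=c1ccoc2c(Cc3ccccc3OCc3ccccc3)c(OCc3ccccc3)c(Cc3cc(Cc4cc(Cc5cc(Cc6ccccc6OCc6ccccc6)ccc5OCc5ccccc5)ccc4OCc4ccccc4)ccc3OCc3ccccc3)c(OCc3ccccc3)c12 | intermediate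
19 | phenylboronic acid | OB(O)c1ccccc1 | starting material
20 | (2S)-5,7-bis(benzyloxy)-8-[2-(benzyloxy)benzyl]-6-{2-(benzyloxy)-5-[2-(benzyloxy)-5-[2-(benzyloxy)-5-[2-(benzyloxy)benzyl]benzyl]benzyl]benzyl}-2-phenylchroman-4-one | O=C1C[C@@H](c2ccccc2)Oc2c(Cc3ccccc3OCc3ccccc3)c(OCc3ccccc3)c(Cc3cc(Cc4cc(Cc5cc(Cc6ccccc6OCc6ccccc6)ccc5OCc5ccccc5)ccc4OCc4ccccc4)ccc3OCc3ccccc3)c(OCc3ccccc3)c21 | intermediate
21 | sarmentosumin C, (2S)-5,7-dihydroxy-8-(2-hydroxybenzyl)-6-{2-hydroxy-5-[2-hydroxy-5-[2-hydroxy-5-(2-hydroxybenzyl)benzyl]benzyl]benzyl}-2-phenylchroman-4-one | O=C1C[C@@H](c2ccccc2)Oc2c(Cc3ccccc3O)c(O)c(Cc3cc(Cc4cc(Cc5cc(Cc6ccccc6O)ccc5O)ccc4O)ccc3O)c(O)c21 | target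

**Totals**
Total step count: 14.
Longest linear sequence: 10 steps (steps 5–14, from 9 to 21). The chromone branch (steps 1–4) joins at step 12.

**Three steps most likely to fail, with fallbacks**

Step 13 (asymmetric conjugate arylation of the electron-rich, 5-alkoxy chromone 18; risk of low conversion or ee). The fallback sets out from 18 and comes back at 20. Chromone 18 is treated with PhMgBr, CuBr·SMe2 and TMSCl in THF at –78 → –20 °C, a stoichiometric cuprate 1,4-addition with silyl trapping that prevents ring opening of the enolate. This gives 5,7-bis(benzyloxy)-8-[2-(benzyloxy)benzyl]-6-(tetra-aryl benzyl)-2-phenyl-4-(trimethylsilyloxy)-2H-chromene F1. Hydrolysis with 1 M HCl in THF gives the racemic heptabenzyl 2-phenylchroman-4-one F2. This is resolved by preparative HPLC on an amylose-type chiral phase, and the (2S)-enantiomer is 20.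

Step 12 (zinc insertion into the large benzylic chloride and coupling at the di-ortho-alkoxy iodide). The fallback sets out from 5 (with alcohol 15) and comes back at 18. Alcohol 15 is added slowly to 5 (2 eq) with Sc(OTf)3 (10 mol %) in MeNO2/CH2Cl2 at rt. This Friedel–Crafts benzylation occurs at C5, the only open position of the most nucleophilic ring, and gives 1-{4,6-bis(benzyloxy)-3-[2-(benzyloxy)benzyl]-5-(tetra-aryl benzyl)-2-hydroxyphenyl}ethan-1-one F3. DMF-DMA in toluene at 95 °C then gives the corresponding (E)-3-(dimethylamino)prop-2-en-1-one F4, which conc. HCl in CH2Cl2 closes to 18. No iodide or organozinc is needed.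

Step 2 (Negishi coupling next to a free chelated phenol, which also depends on the C3 selectivity of step 1). The fallback sets out from 1 and comes back at 5. Compound 1, commercial 2-(benzyloxy)benzaldehyde (O=Cc1ccccc1OCc1ccccc1) and phenylboronic acid 19 are heated in toluene with catalytic propionic acid under Dean–Stark conditions. The boron tether delivers the aldehyde only to the carbon ortho to the free OH and gives 1-{5,7-bis(benzyloxy)-4-[2-(benzyloxy)phenyl]-2-phenyl-4H-1,3,2-benzodioxaborin-8-yl}ethan-1-one F5. Ionic reduction with Et3SiH/TFA in CH2Cl2 at 0 °C, followed by aqueous work-up, gives 5.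

**Further compounds**
F1 | step 13 | 5,7-bis(benzyloxy)-8-[2-(benzyloxy)benzyl]-6-{2-(benzyloxy)-5-[2-(benzyloxy)-5-[2-(benzyloxy)-5-[2-(benzyloxy)benzyl]benzyl]benzyl]benzyl}-2-phenyl-4-(trimethylsilyloxy)-2H-chromene | C[Si](C)(C)OC1=CC(c2ccccc2)Oc2c(Cc3ccccc3OCc3ccccc3)c(OCc3ccccc3)c(Cc3cc(Cc4cc(Cc5cc(Cc6ccccc6OCc6ccccc6)ccc5OCc5ccccc5)ccc4OCc4ccccc4)ccc3OCc3ccccc3)c(OCc3ccccc3)c21
F2 | step 13 | racemic 5,7-bis(benzyloxy)-8-[2-(benzyloxy)benzyl]-6-{2-(benzyloxy)-5-[2-(benzyloxy)-5-[2-(benzyloxy)-5-[2-(benzyloxy)benzyl]benzyl]benzyl]benzyl}-2-phenylchroman-4-one | O=C1CC(c2ccccc2)Oc2c(Cc3ccccc3OCc3ccccc3)c(OCc3ccccc3)c(Cc3cc(Cc4cc(Cc5cc(Cc6ccccc6OCc6ccccc6)ccc5OCc5ccccc5)ccc4OCc4ccccc4)ccc3OCc3ccccc3)c(OCc3ccccc3)c21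
F3 | step 12 | 1-{4,6-bis(benzyloxy)-3-[2-(benzyloxy)benzyl]-5-{2-(benzyloxy)-5-[2-(benzyloxy)-5-[2-(benzyloxy)-5-[2-(benzyloxy)benzyl]benzyl]benzyl]benzyl}-2-hydroxyphenyl}ethan-1-one | CC(=O)c1c(O)c(Cc2ccccc2OCc2ccccc2)c(OCc2ccccc2)c(Cc2cc(Cc3cc(Cc4cc(Cc5ccccc5OCc5ccccc5)ccc4OCc4ccccc4)ccc3OCc3ccccc3)ccc2OCc2ccccc2)c1OCc1ccccc1
F4 | step 12 | (E)-1-{4,6-bis(benzyloxy)-3-[2-(benzyloxy)benzyl]-5-{2-(benzyloxy)-5-[2-(benzyloxy)-5-[2-(benzyloxy)-5-[2-(benzyloxy)benzyl]benzyl]benzyl]benzyl}-2-hydroxyphenyl}-3-(dimethylamino)prop-2-en-1-one | CN(C)/C=C/C(=O)c1c(O)c(Cc2ccccc2OCc2ccccc2)c(OCc2ccccc2)c(Cc2cc(Cc3cc(Cc4cc(Cc5ccccc5OCc5ccccc5)ccc4OCc4ccccc4)ccc3OCc3ccccc3)ccc2OCc2ccccc2)c1OCc1ccccc1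
F5 | step 2 | 1-{5,7-bis(benzyloxy)-4-[2-(benzyloxy)phenyl]-2-phenyl-4H-1,3,2-benzodioxaborin-8-yl}ethan-1-one | CC(=O)c1c2OB(c3ccccc3)OC(c3ccccc3OCc3ccccc3)c2c(OCc2ccccc2)cc1OCc1ccccc1
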